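## Retrosynthetic overview

1. The biaryl bond is never disconnected late: it is traced back to the oxidative 5,5'-coupling of vanillin (1) to dehydrodivanillin (2).
2. Both lignan rings are cut at the benzylic carbon C7 in one operation. The tetrahydrofuran (C7–O) and the tetralin (C7–aryl) both come from one acyclic bis(benzylic alcohol) through quinone-methide-type cations. A tosyloxy group switches off Friedel–Crafts closure in one arm only.
3. C7–C8 of each arm comes from two consecutive Evans aldol reactions on the protected dialdehyde (3). These fix C8; C7 is left to the final cascade.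
4. The tertiary carbinol C8' of each arm comes from L-malic acid (4), alkylated with that arm's own benzyl halide by Seebach's self-regeneration of stereocentres.
5. Ring order: biaryl link in step 1; no ring of the target exists until step 14. There both tetrahydrofurans close first, and the guaiacyl-arm ring then reopens and closes to the tetralin.

Assumption: the target is taken exactly as drawn, including the 3-hydroxy-4-methoxybenzyl group on the tetrahydrofuran arm.

Labels: lignan numbering is used in each arm. C7 is the benzylic carbon on the biaryl ring, C8 the adjacent CH, C9 its CH2OH; C7', C8', C9' belong to the benzyl unit. Arm A is the tetrahydrofuran arm (tosyloxy ring); arm B is the tetralin arm.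

## Route

Step 1
Reactants: 1 vanillin (2 equiv)
Product: 2 dehydrodivanillin (6,6'-dihydroxy-5,5'-dimethoxy-[1,1'-biphenyl]-3,3'-dicarbaldehyde)
Conditions: laccase (Trametes versicolor), O2, acetone–NaOAc buffer pH 5, 25 °C
Reagents that add atoms: none
Why: Oxidative phenol coupling: the phenoxyl radical has its para position blocked by CHO, so it dimerises ortho–ortho (5,5'), and the insoluble dimer precipitates before it is oxidised further.

Step 2
Reactants: 2 dehydrodivanillin
Product: 3 5,5'-dimethoxy-6,6'-bis(methoxymethoxy)-[1,1'-biphenyl]-3,3'-dicarbaldehyde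
Conditions: NaH, MOMCl, DMF, 0 °C → rt
Reagents that add atoms: chloromethyl methyl ether (MOMCl), COCCl
Why: Williamson-type O-alkylation of the bis-phenoxide; MOM survives enolate, boron and hydride steps and falls off in the acid of step 14.

Step 3
Reactants: 4 L-malic acid
Product: 5 2-[(2S,4S)-2-tert-butyl-5-oxo-1,3-dioxolan-4-yl]acetic acid
Conditions: pivaldehyde, p-TsOH (cat.), H2SO4 (cat.), pentane, reflux, Dean–Stark
Reagents that add atoms: pivaldehyde, CC(C)(C)C=O
Why: Acid-catalysed acetalisation of the α-hydroxy acid unit (Seebach dioxolanone); the cis isomer (tert-butyl cis to the CH2CO2H chain) is favoured and crystallises.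

Step 4
Reactants: 6 isovanillyl alcohol (5-(hydroxymethyl)-2-methoxyphenol)
Product: 8 5-(chloromethyl)-2-methoxyphenyl 4-methylbenzenesulfonate, via benzylic tosylate 7 (not isolated)
Conditions: TsCl (2.3 equiv), iPr2NEt, DMAP (cat.), CH2Cl2, 0 °C → rt
Reagents that add atoms: p-toluenesulfonyl chloride, Cc1ccc(cc1)S(Cl)(=O)=O
Why: Sulfonylation of phenol and alcohol; the para-methoxybenzylic tosylate is too labile to persist and is displaced by the chloride released from TsCl, while the aryl tosylate stays as the electron-withdrawing group needed in step 14.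

Step 5
Reactants: 9 vanillyl alcohol (4-(hydroxymethyl)-2-methoxyphenol)
Product: 10 [3-methoxy-4-(methoxymethoxy)phenyl]methanol
Conditions: MOMCl (1.1 equiv), K2CO3, acetone, 0 °C → rt
Reagents that add atoms: chloromethyl methyl ether (MOMCl), COCCl
Why: Selective O-alkylation: only the phenol is deprotonated by K2CO3, so the phenoxide reacts and the neutral benzylic alcohol does not.

Step 6
Reactants: 10 [3-methoxy-4-(methoxymethoxy)phenyl]methanol
Product: 11 4-(bromomethyl)-2-methoxy-1-(methoxymethoxy)benzene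
Conditions: CBr4, PPh3, CH2Cl2, 0 °C; used at once
Reagents that add atoms: carbon tetrabromide, BrC(Br)(Br)Br
Why: Appel reaction under neutral conditions, which the MOM ether tolerates.

Step 7
Reactants: 5 dioxolanone acid; 8 arm A benzylic chloride
Product: 12 2-[(2S,4S)-2-tert-butyl-4-{[4-methoxy-3-(tosyloxy)phenyl]methyl}-5-oxo-1,3-dioxolan-4-yl]acetic acid
Conditions: LiN(SiMe3)2 (2.1 equiv), THF, −78 °C; then 8, NaI (0.1 equiv), −78 → −30 °C; citric acid work-up
Reagents that add atoms: none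
Why: Seebach self-regeneration of stereocentres: the carboxylate–enolate dianion is alkylated anti to the tert-butyl group, so benzyl replaces H with retention and C8' is set (S) from L-malic acid.

Step 8
Reactants: 5 dioxolanone acid; 11 arm B benzylic bromide
Product: 13 2-[(2S,4S)-2-tert-butyl-4-{[3-methoxy-4-(methoxymethoxy)phenyl]methyl}-5-oxo-1,3-dioxolan-4-yl]acetic acid
Conditions: LiN(SiMe3)2 (2.1 equiv), THF, −78 °C; then 11, −78 → −30 °C; citric acid work-up
Reagents that add atoms: none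
Why: Same Seebach enolate alkylation anti to tert-butyl, setting C8' (S) of arm B with retention.

Step 9
Reactants: 12 arm A acid; 14 (S)-4-benzyl-1,3-oxazolidin-2-one
Product: 16 (4S)-4-benzyl-3-{[(2S,4S)-2-tert-butyl-4-{[4-methoxy-3-(tosyloxy)phenyl]methyl}-5-oxo-1,3-dioxolan-4-yl]acetyl}-1,3-oxazolidin-2-one, via mixed pivalic anhydride 15 (not isolated)
Conditions: PivCl, Et3N, THF, −20 °C; then 14, LiCl, −20 °C → rt
Reagents that add atoms: none
Why: N-acylation through the mixed anhydride; the oxazolidinone attacks the CH2C=O carbonyl, not the more hindered pivaloyl or the neopentyl-type dioxolanone carbonyl.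

Step 10
Reactants: 13 arm B acid; 14 (S)-4-benzyl-1,3-oxazolidin-2-one
Product: 18 (4S)-4-benzyl-3-{[(2S,4S)-2-tert-butyl-4-{[3-methoxy-4-(methoxymethoxy)phenyl]methyl}-5-oxo-1,3-dioxolan-4-yl]acetyl}-1,3-oxazolidin-2-one, via mixed pivalic anhydride 17 (not isolated)
Conditions: PivCl, Et3N, THF, −20 °C; then 14, LiCl, −20 °C → rt
Reagents that add atoms: none
Why: Same mixed-anhydride N-acylation as step 9.

Step 11
Reactants: 3 dialdehyde (3.0 equiv, excess recovered); 16 arm A imide
Product: 19 mono-aldol adduct (arm A on one ring, (7S,8R); other CHO free)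
Conditions: n-Bu2BOTf (1.2 equiv), iPr2NEt (1.4 equiv), CH2Cl2, 0 °C; then 3, −78 → 0 °C; pH 7 buffer, MeOH, H2O2, 0 °C
Reagents that add atoms: none
Why: Evans syn aldol: the Z boron enolate reacts through a Zimmerman–Traxler chair on the face opposite the auxiliary benzyl group, which sets C8 (R) by reagent control (C7 comes out S and is erased later); the excess of 3 keeps the reaction at mono-addition.

Step 12
Reactants: 19 mono-aldol adduct; 18 arm B imide (2.2 equiv, excess recovered)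
Product: 20 bis-aldol adduct (both arms attached, (7S,8R) in each)
Conditions: n-Bu2BOTf (2.4 equiv), iPr2NEt (2.8 equiv), CH2Cl2, 0 °C; then 19, −78 → 0 °C; pH 7 buffer, MeOH, H2O2, 0 °C
Reagents that add atoms: none
Why: Second Evans syn aldol with the same auxiliary and facial sense, setting C8 (R) of arm B; one equivalent of enolate is spent on the free hydroxyl of 19 (borinate formed in the flask), hence the excess.

Step 13
Reactants: 20 bis-aldol adduct
Product: 21 octaol (each former CHO carbon now carries a (1S,2R,3S)-1,3,4-trihydroxy-2-(hydroxymethyl)-3-(arylmethyl)butyl chain)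
Conditions: LiBH4, THF, MeOH (2 equiv), 0 °C → rt
Reagents that add atoms: none
Why: Reductive cleavage: both imide carbonyls become C9H2OH and release the auxiliary, and both dioxolanones are reduced to C9'H2OH plus the free tertiary alcohol; aryl tosylate and MOM ethers are inert to LiBH4.

Step 14
Reactants: 21 octaol
Product: 24 5-O-tosyl derivative of the target (tetrahydrofuran arm and tetralin arm formed), via triphenol polyol 22 (not isolated), via bis-tetrahydrofuran 23 (not isolated)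
Conditions: HCl (1.25 M in MeOH), MeOH, 0.01 M, 40 °C, N2
Reagents that add atoms: none
Why: Proposed new method: acid removes the three MOM groups (as dimethoxymethane) and ionises both para-hydroxybenzylic alcohols to protonated quinone methides, which first close reversibly with O9' to tetrahydrofurans on both arms (the 2,3-trans isomer being the stable one), after which only the guaiacyl arm, whose ring carbon para to OMe is nucleophilic, closes irreversibly through a chair-like Friedel–Crafts transition state (aryl trans to C8–CH2OH) to the tetralin, while the arm A ring, whose ortho carbons are para or ortho to OTs and meta to OMe, cannot react and stays as the tetrahydrofuran; the closest known reactions are the acid isomerisation of olivil to cycloolivil and quinone-methide cyclisations of lignan diols.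

Step 15
Reactants: 24 O-tosyl target
Product: 25 target CNP0252244.1
Conditions: KOH (20 equiv), MeOH–H2O 4:1, degassed, 65 °C; then aq. NH4Cl
Reagents that add atoms: none
Why: Hydrolysis of the aryl sulfonate by hydroxide attack at sulfur; no stereocentre is touched, and the only epimerisable centre (C7 of the tetrahydrofuran) already has its stable trans configuration.

## Compound list

1 | vanillin | COc1cc(C=O)ccc1O | starting material
2 | dehydrodivanillin | COc1cc(C=O)cc(-c2cc(C=O)cc(OC)c2O)c1O | intermediate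
3 | 5,5'-dimethoxy-6,6'-bis(methoxymethoxy)-[1,1'-biphenyl]-3,3'-dicarbaldehyde | COCOc1c(OC)cc(C=O)cc1-c1cc(C=O)cc(OC)c1OCOC | intermediate
4 | L-malic acid | O[C@@H](CC(=O)O)C(=O)O | starting material
5 | 2-[(2S,4S)-2-tert-butyl-5-oxo-1,3-dioxolan-4-yl]acetic acid | OC(=O)C[C@@H]1O[C@H](C(C)(C)C)OC1=O | intermediate
6 | isovanillyl alcohol | COc1ccc(CO)cc1O | starting material
7 | 2-methoxy-5-[(tosyloxy)methyl]phenyl tosylate (not isolated) | COc1ccc(COS(=O)(=O)c2ccc(C)cc2)cc1OS(=O)(=O)c1ccc(C)cc1 | intermediate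
8 | 5-(chloromethyl)-2-methoxyphenyl 4-methylbenzenesulfonate | COc1ccc(CCl)cc1OS(=O)(=O)c1ccc(C)cc1 | intermediate
9 | vanillyl alcohol | COc1cc(CO)ccc1O | starting material
10 | [3-methoxy-4-(methoxymethoxy)phenyl]methanol | COCOc1ccc(CO)cc1OC | intermediate
11 | 4-(bromomethyl)-2-methoxy-1-(methoxymethoxy)benzene | COCOc1ccc(CBr)cc1OC | intermediate
12 | arm A acid, 2-[(2S,4S)-2-tert-butyl-4-{[4-methoxy-3-(tosyloxy)phenyl]methyl}-5-oxo-1,3-dioxolan-4-yl]acetic acid | OC(=O)C[C@]1(Cc2ccc(OC)c(OS(=O)(=O)c3ccc(C)cc3)c2)O[C@H](C(C)(C)C)OC1=O | intermediate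
13 | arm B acid, 2-[(2S,4S)-2-tert-butyl-4-{[3-methoxy-4-(methoxymethoxy)phenyl]methyl}-5-oxo-1,3-dioxolan-4-yl]acetic acid | OC(=O)C[C@]1(Cc2ccc(OCOC)c(OC)c2)O[C@H](C(C)(C)C)OC1=O | intermediate
14 | (S)-4-benzyl-1,3-oxazolidin-2-one | O=C1N[C@@H](Cc2ccccc2)CO1 | starting material
15 | mixed pivalic anhydride of 12 (not isolated) | CC(C)(C)C(=O)OC(=O)C[C@]1(Cc2ccc(OC)c(OS(=O)(=O)c3ccc(C)cc3)c2)O[C@H](C(C)(C)C)OC1=O | intermediate
16 | arm A imide, (4S)-4-benzyl-3-(acyl)oxazolidin-2-one with acyl = acetyl of 12 | O=C(C[C@]1(Cc2ccc(OC)c(OS(=O)(=O)c3ccc(C)cc3)c2)O[C@H](C(C)(C)C)OC1=O)N1[C@@H](Cc2ccccc2)COC1=O | intermediate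
17 | mixed pivalic anhydride of 13 (not isolated) | CC(C)(C)C(=O)OC(=O)C[C@]1(Cc2ccc(OCOC)c(OC)c2)O[C@H](C(C)(C)C)OC1=O | intermediate
18 | arm B imide, (4S)-4-benzyl-3-(acyl)oxazolidin-2-one with acyl = acetyl of 13 | O=C(C[C@]1(Cc2ccc(OCOC)c(OC)c2)O[C@H](C(C)(C)C)OC1=O)N1[C@@H](Cc2ccccc2)COC1=O | intermediate
19 | mono-aldol adduct: (2R,3S)-3-hydroxy-3-aryl-2-[dioxolanonyl of 16]propanoyl oxazolidinone, aryl = 5'-formyl-5,5'-dimethoxy-6,6'-bis(methoxymethoxy)biphenyl-3-yl | O=C(N1[C@@H](Cc2ccccc2)COC1=O)[C@H]([C@H](O)c1cc(OC)c(OCOC)c(c1)-c1cc(C=O)cc(OC)c1OCOC)[C@]1(Cc2ccc(OC)c(OS(=O)(=O)c3ccc(C)cc3)c2)O[C@H](C(C)(C)C)OC1=O | intermediate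
20 | bis-aldol adduct: both CHO carbons of 3 are (S)-carbinols, each bonded to the (R)-α-carbon of an acyl oxazolidinone; dioxolanone of 16 on one arm, of 18 on the other | O=C(N1[C@@H](Cc2ccccc2)COC1=O)[C@H]([C@H](O)c1cc(OC)c(OCOC)c(c1)-c1cc(cc(OC)c1OCOC)[C@@H](O)[C@@H](C(=O)N1[C@@H](Cc2ccccc2)COC1=O)[C@]1(Cc2ccc(OC)c(OS(=O)(=O)c3ccc(C)cc3)c2)O[C@H](C(C)(C)C)OC1=O)[C@]1(Cc2ccc(OCOC)c(OC)c2)O[C@H](C(C)(C)C)OC1=O | intermediate
21 | octaol: biaryl of 3 with each CHO replaced by (1S,2R,3S)-1,3,4-trihydroxy-2-(hydroxymethyl)-3-(arylmethyl)butyl; arylmethyl = 4-methoxy-3-(tosyloxy)benzyl (arm A) or 3-methoxy-4-(methoxymethoxy)benzyl (arm B) | OC[C@H]([C@H](O)c1cc(OC)c(OCOC)c(c1)-c1cc(cc(OC)c1OCOC)[C@@H](O)[C@@H](CO)[C@](O)(CO)Cc1ccc(OC)c(OS(=O)(=O)c2ccc(C)cc2)c1)[C@](O)(CO)Cc1ccc(OCOC)c(OC)c1 | intermediate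
22 | triphenol polyol: 21 with all three MOM groups removed (not isolated) | OC[C@H]([C@H](O)c1cc(OC)c(O)c(c1)-c1cc(cc(OC)c1O)[C@@H](O)[C@@H](CO)[C@](O)(CO)Cc1ccc(OC)c(OS(=O)(=O)c2ccc(C)cc2)c1)[C@](O)(CO)Cc1ccc(O)c(OC)c1 | intermediate
23 | bis-tetrahydrofuran: each arm a (2S,3R,4S)-4-hydroxy-3-(hydroxymethyl)-4-(arylmethyl)oxolan-2-yl ring (not isolated) | COc1ccc(C[C@@]2(O)CO[C@H](c3cc(OC)c(O)c(c3)-c3cc(cc(OC)c3O)[C@H]3OC[C@](O)(Cc4ccc(O)c(OC)c4)[C@@H]3CO)[C@H]2CO)cc1OS(=O)(=O)c1ccc(C)cc1 | intermediate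
24 | target with the 3-hydroxyl of the 4-methoxybenzyl ring as tosylate: (2S,3R,4S)-oxolane arm and (1S,2S,3S)-tetralin arm | COc1ccc(C[C@@]2(O)CO[C@H](c3cc(OC)c(O)c(-c4cc([C@H]5c6cc(O)c(OC)cc6C[C@@](O)(CO)[C@@H]5CO)cc(OC)c4O)c3)[C@H]2CO)cc1OS(=O)(=O)c1ccc(C)cc1 | intermediate
25 | CNP0252244.1 | COc1ccc(C[C@@]2(O)CO[C@H](c3cc(OC)c(O)c(-c4cc([C@H]5c6cc(O)c(OC)cc6C[C@@](O)(CO)[C@@H]5CO)cc(OC)c4O)c3)[C@H]2CO)cc1O | target

## Step count and risks

Total: 15 steps. Longest linear sequence: 8 steps (for example steps 4, 7, 9, 11, 12, 13, 14, 15).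

**Step 7 (and its twin, step 8).** The dianion of 5 may react sluggishly or O-alkylate with the functionalised benzylic halide. Fallback, setting out from 5 and 8 and returning at 12: chloride 8 is oxidised (DMSO, NaHCO3, 100 °C, Kornblum) to 5-formyl-2-methoxyphenyl 4-methylbenzenesulfonate F1. The same dianion of 5 adds to this far more reactive aldehyde, again anti to tert-butyl, to give the hydroxybenzyl dioxolanone acid F2 as a carbinol epimer mixture. Ionic hydrogenation (Et3SiH, TFA, CH2Cl2) removes the para-methoxybenzylic hydroxyl and gives 12.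

**Step 11 (and step 12).** The boron enolate next to a quaternary carbon may not form or add. Fallback, setting out from 12 and 3 and returning at 21: acid 12 is coupled through 15 with (S)-4-benzyl-1,3-thiazolidine-2-thione (S=C1N[C@@H](Cc2ccccc2)CS1) to give the N-acylthiazolidinethione of arm A F3. Its smaller chlorotitanium enolate (TiCl4, iPr2NEt, N-methylpyrrolidinone, CH2Cl2, −78 → 0 °C) adds to 3 (3 equiv) in the same syn sense to give the thione mono-aldol adduct F4. A second aldol with 18 as in step 12 gives the mixed bis-aldol adduct F5, and LiBH4 cleaves both auxiliaries and both dioxolanones to reach 21.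

**Step 14.** The one-pot divergence may stall at 23 or give mixtures. Fallback, setting out from 3 and 18 and returning at 24: the rings are formed one after the other. The Evans aldol of 18 with excess 3 gives the arm B mono-aldol adduct F6. Bi(OTf)3 (5 mol %) in MeNO2–CH2Cl2 at 0 °C closes the tetralin by Friedel–Crafts alkylation while O9' is still locked in the dioxolanone, so no tetrahydrofuran can compete; this gives the spiro-dioxolanone tetralin aldehyde F7. The aldol with 16 as in step 12 gives the tetralin bis-adduct F8, and LiBH4 gives the tetralin–open-chain polyol F9. HCl in MeOH then only has to remove MOM and close the tetrahydrofuran of arm A, giving 24.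

## Further compounds

F1 | step 7 | 5-formyl-2-methoxyphenyl 4-methylbenzenesulfonate | COc1ccc(C=O)cc1OS(=O)(=O)c1ccc(C)cc1
F2 | step 7 | 2-[(2S,4R)-2-tert-butyl-4-{hydroxy[4-methoxy-3-(tosyloxy)phenyl]methyl}-5-oxo-1,3-dioxolan-4-yl]acetic acid (carbinol epimers) | OC(=O)C[C@]1(C(O)c2ccc(OC)c(OS(=O)(=O)c3ccc(C)cc3)c2)O[C@H](C(C)(C)C)OC1=O
F3 | step 11 | N-acyl (S)-4-benzylthiazolidine-2-thione of arm A acid 12 | O=C(C[C@]1(Cc2ccc(OC)c(OS(=O)(=O)c3ccc(C)cc3)c2)O[C@H](C(C)(C)C)OC1=O)N1[C@@H](Cc2ccccc2)CSC1=S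
F4 | step 11 | thione mono-aldol adduct (arm A, (7S,8R), other CHO free) | O=C(N1[C@@H](Cc2ccccc2)CSC1=S)[C@H]([C@H](O)c1cc(OC)c(OCOC)c(c1)-c1cc(C=O)cc(OC)c1OCOC)[C@]1(Cc2ccc(OC)c(OS(=O)(=O)c3ccc(C)cc3)c2)O[C@H](C(C)(C)C)OC1=O
F5 | step 11 | mixed bis-aldol adduct (thiazolidinethione on arm A, oxazolidinone on arm B) | O=C(N1[C@@H](Cc2ccccc2)COC1=O)[C@H]([C@H](O)c1cc(OC)c(OCOC)c(c1)-c1cc(cc(OC)c1OCOC)[C@@H](O)[C@@H](C(=O)N1[C@@H](Cc2ccccc2)CSC1=S)[C@]1(Cc2ccc(OC)c(OS(=O)(=O)c3ccc(C)cc3)c2)O[C@H](C(C)(C)C)OC1=O)[C@]1(Cc2ccc(OCOC)c(OC)c2)O[C@H](C(C)(C)C)OC1=O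
F6 | step 14 | arm B mono-aldol adduct ((7S,8R), other CHO free) | O=C(N1[C@@H](Cc2ccccc2)COC1=O)[C@H]([C@H](O)c1cc(OC)c(OCOC)c(c1)-c1cc(C=O)cc(OC)c1OCOC)[C@]1(Cc2ccc(OCOC)c(OC)c2)O[C@H](C(C)(C)C)OC1=O
F7 | step 14 | spiro-dioxolanone tetralin aldehyde (arm B cyclised, 1-aryl trans to the acyl group) | O=Cc1cc(OC)c(OCOC)c(c1)-c1cc(cc(OC)c1OCOC)[C@H]1c2cc(OCOC)c(OC)cc2C[C@]2(O[C@H](C(C)(C)C)OC2=O)[C@@H]1C(=O)N1[C@@H](Cc2ccccc2)COC1=O
F8 | step 14 | tetralin bis-adduct (arm A aldol unit on the second ring) | O=C(N1[C@@H](Cc2ccccc2)COC1=O)[C@H]([C@H](O)c1cc(OC)c(OCOC)c(c1)-c1cc(cc(OC)c1OCOC)[C@H]1c2cc(OCOC)c(OC)cc2C[C@]2(O[C@H](C(C)(C)C)OC2=O)[C@@H]1C(=O)N1[C@@H](Cc2ccccc2)COC1=O)[C@]1(Cc2ccc(OC)c(OS(=O)(=O)c3ccc(C)cc3)c2)O[C@H](C(C)(C)C)OC1=O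
F9 | step 14 | tetralin–open-chain polyol (arm B as MOM-protected cycloolivil unit, arm A as open tetraol) | OC[C@H]([C@H](O)c1cc(OC)c(OCOC)c(c1)-c1cc(cc(OC)c1OCOC)[C@H]1c2cc(OCOC)c(OC)cc2C[C@@](O)(CO)[C@@H]1CO)[C@](O)(CO)Cc1ccc(OC)c(OS(=O)(=O)c2ccc(C)cc2)c1
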